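**Plan**

- Retrosynthesis: cut the C5–propenyl bond (aryl chloride as placeholder), then O1–C2 of the dihydrofuran ring, then the C2–O, C2–C1' and C2–C3 bonds back to a C3 boronic ester, and finally C3–CH3 and C3–C3a back to an arylboronic ester.
- Forward: the chain grows on boron. The arylboronic ester is homologated to the C3 boronate, a second homologation inserts C2 and attaches the trimethoxyphenyl ring, boron is exchanged for oxygen, the dihydrofuran ring (the only ring made) closes by O1–C2 bond formation, and the propenyl group is coupled last.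
- Enabling feature: C2 is a CH bonded to C3, to C1' of the trimethoxyphenyl ring and to O1. It can therefore be the carbon of dichloromethane inserted into the C3–B bond, arylated by a boron-to-carbon shift and oxygenated at the C–B bond.
- Stereochemistry: one (S,S)-1,2-dicyclohexylethane-1,2-diol director on boron selects the chloride lost in each homologation. The Grignard displacements invert, the oxidation retains and the ring closure inverts, which gives (2R,3R), trans.

Key step: step 8

Remark: the sense of induction is assumed to follow the established behaviour of twofold-symmetric diol boronates with LiCHCl2/ZnCl2, where an (R,R)-diol gives the (αS)-chloro boronate; on that basis the (S,S)-diol is the director required for the 2R,3R series.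

**Route**

Step 1
Reactants: 1 4-chloro-2-methoxyphenol
Product: 2 2-bromo-4-chloro-6-methoxyphenol
Conditions: Br2, NaOAc, AcOH, rt
Reagents that add atoms: bromine, BrBr
Why: Electrophilic aromatic bromination should take the only free position ortho to the hydroxyl group, the strongest director, because its para position carries chlorine.

Step 2
Reactants: 2 2-bromo-4-chloro-6-methoxyphenol
Product: 3 1-bromo-5-chloro-3-methoxy-2-(methoxymethoxy)benzene
Conditions: NaH, MOMCl, DMF, 0 °C to rt
Reagents that add atoms: chloromethyl methyl ether, COCCl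
Why: Williamson-type O-alkylation of the sodium phenoxide should protect the hindered phenol as an acetal that tolerates organolithium and Grignard reagents.

Step 3
Reactants: 3 1-bromo-5-chloro-3-methoxy-2-(methoxymethoxy)benzene
Product: 5 [5-chloro-3-methoxy-2-(methoxymethoxy)phenyl]boronic acid, via aryllithium 4 (not isolated)
Conditions: n-BuLi, THF, –78 °C; B(OiPr)3, –78 °C to rt; 1 M HCl to pH 5, 0 °C
Reagents that add atoms: triisopropyl borate, CC(C)OB(OC(C)C)OC(C)C; water, O
Why: Bromine–lithium exchange is far faster than chlorine–lithium exchange and gives an aryllithium held by the neighbouring acetal oxygen, which is borylated by the trialkyl borate and released as the boronic acid on mild hydrolysis.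

Step 4
Reactants: 5 [5-chloro-3-methoxy-2-(methoxymethoxy)phenyl]boronic acid; 6 (1S,2S)-1,2-dicyclohexylethane-1,2-diol
Product: 7 (4S,5S)-2-[5-chloro-3-methoxy-2-(methoxymethoxy)phenyl]-4,5-dicyclohexyl-1,3,2-dioxaborolane
Conditions: MgSO4, Et2O, rt
Reagents that add atoms: none
Why: Boronic ester formation by condensation with a 1,2-diol is driven by removal of water and gives the robust dioxaborolane that carries the chiral director.

Step 5
Reactants: 8 dichloromethane
Product: 9 dichloromethyllithium (THF solution at –100 °C, used at once)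
Conditions: n-BuLi (hexanes), THF, –100 °C
Reagents that add atoms: n-butyllithium, [Li]CCCC
Why: Deprotonation of dichloromethane by n-BuLi is fast at –100 °C, where the carbenoid survives long enough to be trapped by a boronic ester; because the solution cannot be stored, this preparation is carried out afresh immediately before step 6 and again immediately before step 8.

Step 6
Reactants: 7 (4S,5S)-2-[5-chloro-3-methoxy-2-(methoxymethoxy)phenyl]-4,5-dicyclohexyl-1,3,2-dioxaborolane; 9 dichloromethyllithium
Product: 11 (4S,5S)-2-{(1R)-1-[5-chloro-3-methoxy-2-(methoxymethoxy)phenyl]ethyl}-4,5-dicyclohexyl-1,3,2-dioxaborolane, via α-chlorobenzyl boronate 10 (not isolated)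
Conditions: 9 (fresh, THF, –100 °C), then 7 (THF); ZnCl2 (THF), –100 to 0 °C; MeMgBr (1.2 equiv), –78 °C to rt
Reagents that add atoms: methylmagnesium bromide, C[Mg]Br
Why: In this Matteson homologation 9 adds to boron, ZnCl2 promotes the aryl shift with loss of the chloride selected by the (S,S)-diol to give the (R)-chloride 10, and methyl then migrates from boron to carbon with inversion to set C3 as R, the chloride being consumed cold and without isolation because benzylic chloro boronates exchange chloride readily.

Step 7
Reactants: 12 5-bromo-1,2,3-trimethoxybenzene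
Product: 13 (3,4,5-trimethoxyphenyl)magnesium bromide (THF solution, titrated and used directly)
Conditions: Mg turnings, I2 (cat.), THF, reflux
Reagents that add atoms: magnesium, [Mg]
Why: Grignard formation by insertion of magnesium into the aryl–bromine bond is routine for this electron-rich aryl bromide.

Step 8
Reactants: 11 (4S,5S)-2-{(1R)-1-[5-chloro-3-methoxy-2-(methoxymethoxy)phenyl]ethyl}-4,5-dicyclohexyl-1,3,2-dioxaborolane; 9 dichloromethyllithium; 13 (3,4,5-trimethoxyphenyl)magnesium bromide
Product: 15 (4S,5S)-2-[(1S,2S)-2-[5-chloro-3-methoxy-2-(methoxymethoxy)phenyl]-1-(3,4,5-trimethoxyphenyl)propyl]-4,5-dicyclohexyl-1,3,2-dioxaborolane, via α-chloro boronate 14 (not isolated)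
Conditions: 9 (fresh, THF, –100 °C), then 11 (THF); ZnCl2 (THF), –100 °C to rt; then 13 (1.2 equiv), –78 °C to rt
Reagents that add atoms: none
Why: Dichloromethyllithium 9 adds to the trigonal boron of 11 to give a tetracoordinate borate, and ZnCl2 then assists departure of one of the two diastereotopic chlorides while C3 shifts from boron to carbon with retention, forming C2–C3 and the (1R)-chloride 14; Grignard reagent 13 next forms a second borate whose aryl group migrates antiperiplanar to the remaining chloride with inversion, forming C2–C1'. The closest known reaction type is the Matteson homologation of a chiral-diol boronic ester followed by Grignard displacement, that is, two consecutive 1,2-metallate shifts. No ring is formed in this step. The new stereocentre C2 is controlled by the (S,S)-dicyclohexylethanediol unit on boron, which decides which chloride leaves, and the invertive aryl transfer then fixes the S configuration at the boron-bearing carbon, while C3 is carried through unchanged. The step needs diastereoselection between the two chlorides irrespective of the existing C3 centre, which the twofold-symmetric dioxaborolane chelated to zinc should secure, and chemoselection for boron, which holds because the aryl chloride, the methyl ethers and the methoxymethyl acetal react neither with the carbenoid at –100 °C nor with the Grignard reagent.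

Step 9
Reactants: 15 (4S,5S)-2-[(1S,2S)-2-[5-chloro-3-methoxy-2-(methoxymethoxy)phenyl]-1-(3,4,5-trimethoxyphenyl)propyl]-4,5-dicyclohexyl-1,3,2-dioxaborolane
Product: 16 4-chloro-2-[(1S,2S)-1-[(4S,5S)-4,5-dicyclohexyl-1,3,2-dioxaborolan-2-yl]-1-(3,4,5-trimethoxyphenyl)propan-2-yl]-6-methoxyphenol
Conditions: HCl (1.25 M in MeOH), THF, rt to 40 °C
Reagents that add atoms: none
Why: Acid-catalysed acetal methanolysis should remove the aryl methoxymethyl ether while the acid-stable dioxaborolane and C–B bond are untouched, and at this stage there is no benzylic alcohol that could ionise.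

Step 10
Reactants: 16 4-chloro-2-[(1S,2S)-1-[(4S,5S)-4,5-dicyclohexyl-1,3,2-dioxaborolan-2-yl]-1-(3,4,5-trimethoxyphenyl)propan-2-yl]-6-methoxyphenol
Product: 17 4-chloro-2-[(1S,2R)-1-hydroxy-1-(3,4,5-trimethoxyphenyl)propan-2-yl]-6-methoxyphenol
Conditions: H2O2 (30%), NaOH, THF/H2O, 0 °C to rt
Reagents that add atoms: hydrogen peroxide, OO
Why: Oxidation of the carbon–boron bond by hydroperoxide proceeds through 1,2-migration of carbon from boron to oxygen with retention, so the (S)-carbinol is expected and the director diol is released.

Step 11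
Reactants: 17 4-chloro-2-[(1S,2R)-1-hydroxy-1-(3,4,5-trimethoxyphenyl)propan-2-yl]-6-methoxyphenol
Product: 18 (2R,3R)-5-chloro-7-methoxy-3-methyl-2-(3,4,5-trimethoxyphenyl)-2,3-dihydro-1-benzofuran
Conditions: PPh3, DIAD, THF, 0 °C to rt
Reagents that add atoms: none
Why: In this intramolecular Mitsunobu etherification the phenol, as the acidic partner, displaces the oxyphosphonium group of the benzylic alcohol in a 5-exo-tet substitution with inversion, which turns the (S)-carbinol into (2R) and places the aryl group trans to the C3 methyl group.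

Step 12
Reactants: 18 (2R,3R)-5-chloro-7-methoxy-3-methyl-2-(3,4,5-trimethoxyphenyl)-2,3-dihydro-1-benzofuran
Product: 19 (2R,3R)-7-methoxy-3-methyl-5-[(E)-prop-1-en-1-yl]-2-(3,4,5-trimethoxyphenyl)-2,3-dihydro-1-benzofuran
Conditions: (E)-prop-1-enylboronic acid pinacol ester, Pd(OAc)2, SPhos, K3PO4, toluene/H2O, 100 °C
Reagents that add atoms: (E)-4,4,5,5-tetramethyl-2-(prop-1-en-1-yl)-1,3,2-dioxaborolane, C/C=C/B1OC(C)(C)C(C)(C)O1
Why: In this Suzuki–Miyaura coupling the electron-rich dialkylbiarylphosphine should allow oxidative addition of the electron-rich aryl chloride, and transmetallation and reductive elimination keep the E geometry of the propenyl group.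

**Compound list**

1 | 4-chloro-2-methoxyphenol | COc1cc(Cl)ccc1O | starting material
2 | 2-bromo-4-chloro-6-methoxyphenol | COc1cc(Cl)cc(Br)c1O | intermediate
3 | 1-bromo-5-chloro-3-methoxy-2-(methoxymethoxy)benzene | COCOc1c(Br)cc(Cl)cc1OC | intermediate
4 | [5-chloro-3-methoxy-2-(methoxymethoxy)phenyl]lithium (not isolated) | COCOc1c([Li])cc(Cl)cc1OC | intermediate
5 | [5-chloro-3-methoxy-2-(methoxymethoxy)phenyl]boronic acid | COCOc1c(OC)cc(Cl)cc1B(O)O | intermediate
6 | (1S,2S)-1,2-dicyclohexylethane-1,2-diol | O[C@@H](C1CCCCC1)[C@@H](O)C1CCCCC1 | starting material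
7 | (4S,5S)-2-[5-chloro-3-methoxy-2-(methoxymethoxy)phenyl]-4,5-dicyclohexyl-1,3,2-dioxaborolane | COCOc1c(OC)cc(Cl)cc1B1O[C@@H](C2CCCCC2)[C@H](C2CCCCC2)O1 | intermediate
8 | dichloromethane | ClCCl | starting material
9 | dichloromethyllithium (THF solution at –100 °C, used at once) | [Li]C(Cl)Cl | intermediate
10 | (4S,5S)-2-{(R)-chloro[5-chloro-3-methoxy-2-(methoxymethoxy)phenyl]methyl}-4,5-dicyclohexyl-1,3,2-dioxaborolane (not isolated) | COCOc1c(OC)cc(Cl)cc1[C@H](Cl)B1O[C@@H](C2CCCCC2)[C@H](C2CCCCC2)O1 | intermediate
11 | (4S,5S)-2-{(1R)-1-[5-chloro-3-methoxy-2-(methoxymethoxy)phenyl]ethyl}-4,5-dicyclohexyl-1,3,2-dioxaborolane | COCOc1c(OC)cc(Cl)cc1[C@@H](C)B1O[C@@H](C2CCCCC2)[C@H](C2CCCCC2)O1 | intermediate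
12 | 5-bromo-1,2,3-trimethoxybenzene | COc1cc(Br)cc(OC)c1OC | starting material
13 | (3,4,5-trimethoxyphenyl)magnesium bromide | COc1cc([Mg]Br)cc(OC)c1OC | intermediate
14 | (4S,5S)-2-{(1R,2R)-1-chloro-2-[5-chloro-3-methoxy-2-(methoxymethoxy)phenyl]propyl}-4,5-dicyclohexyl-1,3,2-dioxaborolane (not isolated) | COCOc1c(OC)cc(Cl)cc1[C@@H](C)[C@H](Cl)B1O[C@@H](C2CCCCC2)[C@H](C2CCCCC2)O1 | intermediate
15 | (4S,5S)-2-[(1S,2S)-2-[5-chloro-3-methoxy-2-(methoxymethoxy)phenyl]-1-(3,4,5-trimethoxyphenyl)propyl]-4,5-dicyclohexyl-1,3,2-dioxaborolane | COCOc1c(OC)cc(Cl)cc1[C@@H](C)[C@H](B1O[C@@H](C2CCCCC2)[C@H](C2CCCCC2)O1)c1cc(OC)c(OC)c(OC)c1 | intermediate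
16 | 4-chloro-2-[(1S,2S)-1-[(4S,5S)-4,5-dicyclohexyl-1,3,2-dioxaborolan-2-yl]-1-(3,4,5-trimethoxyphenyl)propan-2-yl]-6-methoxyphenol | Oc1c(OC)cc(Cl)cc1[C@@H](C)[C@H](B1O[C@@H](C2CCCCC2)[C@H](C2CCCCC2)O1)c1cc(OC)c(OC)c(OC)c1 | intermediate
17 | 4-chloro-2-[(1S,2R)-1-hydroxy-1-(3,4,5-trimethoxyphenyl)propan-2-yl]-6-methoxyphenol | Oc1c(OC)cc(Cl)cc1[C@@H](C)[C@H](O)c1cc(OC)c(OC)c(OC)c1 | intermediate
18 | (2R,3R)-5-chloro-7-methoxy-3-methyl-2-(3,4,5-trimethoxyphenyl)-2,3-dihydro-1-benzofuran | Clc1cc(OC)c2c(c1)[C@@H](C)[C@H](c1cc(OC)c(OC)c(OC)c1)O2 | intermediate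
19 | (2R,3R)-7-methoxy-3-methyl-5-[(E)-prop-1-en-1-yl]-2-(3,4,5-trimethoxyphenyl)-2,3-dihydro-1-benzofuran | C/C=C/c1cc(OC)c2c(c1)[C@@H](C)[C@H](c1cc(OC)c(OC)c(OC)c1)O2 | target

**Totals**

Total step count: 12 numbered steps. Longest linear sequence: 10 steps (steps 1–4, 6 and 8–12, from compound 1). Steps 5 and 7 are one-step reagent preparations on side branches; step 5 is run twice, once before step 6 and once before step 8.

**Steps most likely to fail**

1. Step 6. Exchange of chloride at the benzylic carbon of the chloro boronate, promoted by the lithium chloride formed in the first shift, may run ahead of the methyl transfer and erode the configuration at C3. The fallback sets out from 7 and comes back to the route at 11, and replaces the chloro boronate by a lithiation–borylation. Ethyl N,N-diisopropylcarbamate F1 would be made from ethanol, NaH and N,N-diisopropylcarbamoyl chloride. Deprotonation with s-BuLi and (–)-sparteine in Et2O at –78 °C should give (S)-1-lithioethyl N,N-diisopropylcarbamate F2. This adds to boronate 7 with retention to give the lithium borate of 7 bearing the (1S)-1-(diisopropylcarbamoyloxy)ethyl group F3. Warming with MgBr2·OEt2 then lets the aryl group migrate with inversion and expel the carbamate, giving 11 after NH4Cl work-up. C3 is then set by the sparteine-controlled deprotonation and no epimerisable halide is involved.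

2. Step 8. Transfer of the aryl group to the congested chloro carbon, which carries a branched neighbour, may be slow, so that loss of HCl toward an alkenyl boronate or breakdown of the borate competes. The fallback sets out from 11 and comes back at 18. The first half of step 8 is kept as far as 14, which is oxidised in the same flask with H2O2 in pH 8 sodium phosphate buffer to (2R)-2-[5-chloro-3-methoxy-2-(methoxymethoxy)phenyl]propanal F4, used at once because the α-aryl aldehyde can racemise. Addition of 13 at –78 °C and NH4Cl work-up should give (1S,2R)-2-[5-chloro-3-methoxy-2-(methoxymethoxy)phenyl]-1-(3,4,5-trimethoxyphenyl)propan-1-ol F5 as the major isomer predicted by the Felkin–Anh model, together with its C1 epimer, (1R,2R)-2-[5-chloro-3-methoxy-2-(methoxymethoxy)phenyl]-1-(3,4,5-trimethoxyphenyl)propan-1-ol F6. HCl in MeOH then removes the acetal from both, giving 17 and its epimer 4-chloro-2-[(1R,2R)-1-hydroxy-1-(3,4,5-trimethoxyphenyl)propan-2-yl]-6-methoxyphenol F7, and closes the ring through the common trimethoxybenzyl cation, so that both epimers converge on trans-configured 18. C2 is in that case set by substrate control from C3.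

3. Step 11. Ionisation of the activated benzylic alcohol, favoured by the trimethoxyphenyl ring, may run ahead of the invertive attack of the phenoxide and lead to elimination toward the diarylpropene or to partial loss of stereospecificity. The fallback sets out from 17 and comes back at 18, and it makes no new compound, F0. The ring would be closed with catalytic p-toluenesulfonic acid in CH2Cl2 at 0 °C. The benzylic cation is captured by the phenol, any alkene formed is reprotonated to the same cation, and the 2,3-trans isomer should prevail because the aryl and methyl groups avoid each other. This exchanges stereospecific inversion for substrate control by C3.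

**Further compounds**

F1 | step 6 | ethyl N,N-diisopropylcarbamate | CCOC(=O)N(C(C)C)C(C)C
F2 | step 6 | (S)-1-lithioethyl N,N-diisopropylcarbamate | C[C@H]([Li])OC(=O)N(C(C)C)C(C)C
F3 | step 6 | lithium (4S,5S)-2-[5-chloro-3-methoxy-2-(methoxymethoxy)phenyl]-4,5-dicyclohexyl-2-[(1S)-1-(diisopropylcarbamoyloxy)ethyl]-1,3,2-dioxaborolan-2-uide | [Li+].C[C@@H](OC(=O)N(C(C)C)C(C)C)[B-]1(c2cc(Cl)cc(OC)c2OCOC)O[C@@H](C2CCCCC2)[C@H](C2CCCCC2)O1
F4 | step 8 | (2R)-2-[5-chloro-3-methoxy-2-(methoxymethoxy)phenyl]propanal | COCOc1c(OC)cc(Cl)cc1[C@@H](C)C=O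
F5 | step 8 | (1S,2R)-2-[5-chloro-3-methoxy-2-(methoxymethoxy)phenyl]-1-(3,4,5-trimethoxyphenyl)propan-1-ol | COCOc1c(OC)cc(Cl)cc1[C@@H](C)[C@H](O)c1cc(OC)c(OC)c(OC)c1
F6 | step 8 | (1R,2R)-2-[5-chloro-3-methoxy-2-(methoxymethoxy)phenyl]-1-(3,4,5-trimethoxyphenyl)propan-1-ol | COCOc1c(OC)cc(Cl)cc1[C@@H](C)[C@@H](O)c1cc(OC)c(OC)c(OC)c1
F7 | step 8 | 4-chloro-2-[(1R,2R)-1-hydroxy-1-(3,4,5-trimethoxyphenyl)propan-2-yl]-6-methoxyphenol | Oc1c(OC)cc(Cl)cc1[C@@H](C)[C@@H](O)c1cc(OC)c(OC)c(OC)c1
F0 | step 11 | none | none
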